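- We start from amounts: the violet run charged 0.70 M of first end groups and the grey run 1.1 M, with equal equivalents of solid second end groups, so the pair shows what a larger charge does to the percent of links.

| flask | first end groups | solid second end groups | remark | time |
|---|---|---|---|---|
| violet | 0.70 M | 1.1 equiv | run made earlier |  |
| grey | 1.1 M | 1.1 equiv | run made earlier |  |
| flask | 0.50 M | 1.10 equiv |  | 40 h |

| run | time / h | links / % |
|---|---|---|
| violet | 2.00 | 2.6 |
| violet | 6.00 | 7.3 |
| violet | 12.0 | 14.7 |
| violet | 15.0 | 19.0 |
| violet | 25.0 | 26.4 |
| grey | 5.00 | 5.2 |
| grey | 10.0 | 10.9 |
| grey | 15.0 | 17.6 |
| grey | 20.0 | 22.7 |
| grey | 25.0 | 25.7 |

(each reading ± 1 percentage point)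

- what was read earlier has a scatter of 1 percentage point, one standard deviation
- at the start none of the solid second end groups is in solution

- dawn: doubling the solubility of the solid second end groups, all else as stated
- winter: doubling the dissolution coefficient of the solid second end groups, all else as stated

* the links standing at 40 h, as a percentage of the first end groups charged
* the change that raises the amount of links at 40 h, in percent of the first end groups charged most ("none" if none brings more than 2 percentage points) (dawn / winter / none)
* amount of links at 40 h, in percent of the first end groups charged, after winter

- Turn the question round: for winter to beat dawn, dissolution would have to be the rate-limiting step. If it fed a fixed amount in M per hour that does not grow with the solid, that feed would be shared over a larger charge, so grey percentages would stand at 0.636 of violet ones at equal times.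
- Summing the readings at 15.0 h and 25.0 h, grey stands at 0.954 of violet. These scattered readings give a charge penalty of 0.105, the power of the charge by which the percent of links at equal time falls: 1 for a fixed feed, 0 for pseudo-first-order behaviour.
- The grey sum stands 14 percentage points above the fixed-feed value, against a scatter of 1 point per reading. Because the penalty is far below 1, we set the fixed feed aside and expect dawn to beat winter, though a feed growing with the solid, charged at 1.1 equiv in both runs, would also give 0.
- We stretch the violet curve to 40 h as a steady percent loss of the part that is not links, then correct it by the penalty for 0.50 M, which gives our own 40.2 %.
- The forecast gives 40 %, dawn as best, and 41 % after winter, on the ground: “Dissolved second end groups therefore look held near saturation”.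

    first end groups + second end groups → links (k = 0.00180 M⁻¹ min⁻¹)
    solid second end groups ⇌ second end groups, rate k2*(cs2 - [second end groups]) while solid is left; crystals form when [second end groups] > cs2 (solubility = 0.200 M, k = 0.00880 min⁻¹)
    first end groups + second end groups → rings, rate k3*[first end groups] as long as [second end groups] is above zero (k = 2.80 × 10⁻⁴ min⁻¹)

- The flask gives 38.9 % of links at 40 h, with dawn adding 12 points and winter 2.4 points, so dawn is best, and 41.3 % stands after winter. Beside its links, the flask at that time holds 36.8 % of rings, and 24 % of the charged first end groups are left. The penalty read from the runs, 0.105, puts the neighbour flask with 1.2 M of first end groups, equivalents and time held, at 0.912 of this flask's links, where a fixed feed would put it at 0.417. That neighbour stands at 34.9 % of links, 0.897 of this flask.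

The runs are simulated with constants of no real substance, and the scatter is random.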